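## The problem

The target is a polyprenylated acylphloroglucinol on a bicyclo[3.3.1]nonane-2,4,9-trione core. Ring B (C1–C2–C3–C4–C5–C9) is the enolised trione, aroylated at C3. Ring A (C1–C9–C5–C6–C7–C8) carries geranyl at C7 and methyl plus homoprenyl at C8, and both bridgeheads, C1 (next to C8) and C5, are quaternary and prenylated. There are four stereocentres (C1, C5, C7, C8), three of them quaternary and three contiguous; C1 and C5 are tied together by the C9 bridge, so the independent elements are C7, C8 and the sense of the bicycle relative to them. C7, once set, can steer the closure of ring A through a chair in which geranyl is equatorial and so control C1 and C5. C8, whose two carbon chains differ little in size, cannot be left to conformational bias and needs a stereospecific event. Five trisubstituted alkenes exclude hydrogenation, strong acid, metathesis and unselective electrophiles or radicals. The enolised aroyl triketone and the phenol are prone to acid-induced cyclisation onto the prenyl groups and to retro-Claisen cleavage, so they must be unveiled last, under base. The feature that opens the key step is the C1–C8 bond, which joins a bridgehead to the fully substituted C8. Before it exists, ring B can be a 1,5-dimethoxycyclohexa-1,4-diene whose quaternary carbon (future C5) is flanked by two identical enol ether arms, and C8 can be the tertiary carbon of a trisubstituted epoxide on the side chain.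

## Retrosynthesis

**C3–aroyl bond and the two O-protecting groups.** Target 41 is taken back to its C4 methyl ether / aryl silyl ether 40. Compound 40 is cut at the C3–C(aroyl) bond into vinylogous ester 35 and acid chloride 38, which comes from 3-hydroxybenzoic acid 36 through the bis-silyl compound 37. Cutting here, and not at a prenyl group, keeps the aroylated triketone, the least robust array in the molecule, out of every earlier step. Compound 35 is simpler by the aryl ketone and the acidic enol. The forward steps must lithiate C3 selectively and free both oxygens under base.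

**C8 side chain.** Compound 35 is cut inside the homoprenyl chain, between its second and third carbon, into the C8-vinyl compound 32 and 1-bromo-2-methylprop-1-ene 33. This follows from the key step: an epoxide opening at C8 necessarily leaves oxygen on the carbon next to C8, so homoprenyl cannot be carried through it. Vinyl is the smallest handle that an oxygenated two-carbon stub can become. The forward reaction must hydroborate the only monosubstituted alkene beside four trisubstituted ones and two hindered carbonyls, then couple.

**C1–prenyl bond.** Compound 32 is cut into 30 and prenyl bromide 20. C1 is the one bridgehead the key step leaves unsubstituted, and it lies between the C2 and C9 carbonyls, so it can be lithiated and alkylated with retention. Doing so on 30, where C8 bears only methyl and vinyl, places the alkylation at the least crowded stage.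

**Adjustments back to the cyclisation product.** The vinyl group of 30 comes from aldehyde 29 (C=C cut), 29 from diol 28 (glycol cleavage), 28 from bis-silyl ether 27, and the C2 carbonyl of 27 from enol ether 26. Oxidising C2 directly after the cyclisation converts the acid-labile enol ether into a robust vinylogous ester before anything else is attempted. These steps form no skeletal bond and are the price of the epoxide route.

**C1–C8 bond (key disconnection).** Compound 26 is opened to the monocyclic diene 24, in which C8 is the tertiary epoxide carbon. Against cutting C5–C6 or a bond of ring B, this removes one ring and three stereocentres (C1, C5, C8) in one step. The precursor's only stereocentres are then C7 and the epoxide. The forward reaction must deliver one enol ether arm to C8 with inversion, let C7 choose the arm, and spare the other arm as the regiodefined C4 oxygen.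

**C5–C6 bond and the diene.** Compound 24 is cut into iodide 17 and diene 22; 22 comes from 19 and 20, and 19 from 1,3-dimethoxybenzene 18. The quaternary carbon arises by two alkylations of one carbon and, its arms being identical, carries no stereochemical burden. The forward step asks a tertiary pentadienyl anion to displace a β-branched primary iodide.

**Epoxide.** Compound 17 goes back through epoxy alcohol 16 to allylic alcohol 15 (both epoxide C–O bonds cut), and 15 through 14 and 13 to imide 12. Sharpless epoxidation is reagent-controlled and picks the single alkene that bears an allylic hydroxyl out of three trisubstituted alkenes. E geometry plus the tartrate fix both epoxide carbons.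

**C7–geranyl bond.** Compound 12 is cut into imide 9 and geranyl bromide 10; 9 comes from acid 6 and oxazolidinone 7. Cutting the geranyl bond rather than C6–C7 or C7–C8 uses a reactive allylic bromide and an enolate whose α-carbon already carries the alkene. The auxiliary sets C7.

**The E-trisubstituted alkene.** Acid 6 goes back through 5 to allylic alcohol 4, and 4 to alkyne 1 by cutting the C–CH3 and C–CH2OH bonds. Syn carboalumination fixes the geometry, which equilibrating olefinations would not.

## Roads not taken

**Alternative 1:** The cuts are the C8–homoprenyl and C1–prenyl bonds on a preformed ring A, with ring B built afterwards. In the forward key step an organocopper reagent carrying the homoprenyl chain adds to C8 of (S)-4-geranyl-3-methylcyclohex-2-enone A1 anti to the C7 substituent, and the C1 enolate is trapped with 20 to give cyclohexanone A2.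
- Merits: the conjugate addition/alkylation is well known, the trans addition gives the correct C7/C8 relationship, and a fully decorated ring A is reached in far fewer steps than the eleven linear steps to 24. In this respect it is better than the chosen plan.
- Weak points: addition to a β,β-disubstituted enone next to a branched carbon is sluggish. More seriously, ring B must then be annulated onto A2: after C5 prenylation a three-carbon unit has to be acylated onto two fully hindered α-carbons, creating both bridgehead quaternary centres in one notoriously inefficient operation. The resulting trione has no regiodefined enol ether, and A1 must be made enantiopure first.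
- Comparison: the chosen plan carries ring B from the start with its C4 oxygen differentiated and sets three stereocentres in the ring closure. It pays with a longer approach to the cyclisation substrate.

**Alternative 2:** The cut is C5–C6. In the forward step the enolised C5 of a dearomatised acylphloroglucinol adds to an acrylate terminus (C6), ring A closes, and the C7 ester equilibrates to bicyclic ester A3.
- Merits: ring B, all three ring carbonyls and the aroyl group come from a cheap aromatic. No allylic oxidation, bridgehead lithiation or late aroylation is needed. In oxidation-state economy of the core it is better than the chosen plan.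
- Weak points: geranyl must be built from the C7 ester afterwards. That means chemoselective reduction beside three ketone-level carbonyls, then chain extension to an E-trisubstituted alkene through an epimerisable C7 aldehyde. C8 and C1 arise in a dearomative Claisen step that differentiates methyl from homoprenyl only by alkene geometry and has no reagent control of absolute sense.
- Comparison: the chosen plan has geranyl intact from step 5 and takes its absolute configuration from two reagent-controlled steps. It pays with the C2 oxidation and the late C1 and C3 functionalisations.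

**Alternative 3:** The cuts are C6–C7 and C1–C8 in a Michael/aldol annulation. The enamine of (E)-5,9-dimethyldeca-4,8-dienal A4 adds to methyl vinyl ketone A5, and aldol condensation closes ring A as (S)-4-geranylcyclohex-2-enone A6.
- Merits: C7 is set catalytically in one or two steps from simple materials. For C7 alone it is clearly better than the auxiliary route, which needs six steps to reach that centre.
- Weak points: A6 has neither C8 substituent. C8 needs two successive C–C bonds (conjugate methylation, re-dehydrogenation to A1, then the key step of Alternative 1). It is therefore an entry to Alternative 1 and inherits its ring B problem.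
- Comparison: equal or better for C7, weaker for everything else. The chosen plan spends more steps on C7 but uses that centre to control C1 and C5 in the ring closure.

Key step: step 14

Remark on the chemistry: core locants are C9 (bridging ketone), C1 (bridgehead next to C8), C2–C4 (trione bridge), C5, C6–C8, and acyclic carbons take the locant they will have; geranyl = (2E)-3,7-dimethylocta-2,6-dien-1-yl, prenyl = 3-methylbut-2-en-1-yl, homoprenyl = 4-methylpent-3-en-1-yl.
Assumption: silyl ether 1 is treated as a catalogue compound, and the oxocarbenium ion 25 is assumed to persist until the aqueous quench.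

Step 1
Reactants: 1 tert-butyl(but-3-yn-1-yloxy)dimethylsilane
Product: 4 (E)-5-(tert-butyldimethylsilyloxy)-3-methylpent-2-en-1-ol, via alkenyldimethylalane 2 (not isolated), via lithium alkenylaluminate 3 (not isolated)
Conditions: Me3Al, Cp2ZrCl2 (cat.), CH2Cl2, 0 °C to rt; n-BuLi, THF, −78 °C; (CH2O)n, −78 °C to rt
Reagents that add atoms: trimethylaluminium C[Al](C)C; paraformaldehyde (as formaldehyde) C=O
Why: Negishi zirconium-catalysed carboalumination adds methyl and aluminium syn across the terminal alkyne with methyl on the internal carbon; the aluminate is hydroxymethylated with retention, so the alkene should emerge as the E isomer only.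

Step 2
Reactants: 4 (E)-5-(tert-butyldimethylsilyloxy)-3-methylpent-2-en-1-ol
Product: 5 (E)-5-(tert-butyldimethylsilyloxy)-1-(tert-butyldiphenylsilyloxy)-3-methylpent-2-ene
Conditions: TBDPSCl, imidazole, CH2Cl2, rt
Reagents that add atoms: tert-butyl(chloro)diphenylsilane CC(C)(C)[Si](Cl)(c1ccccc1)c1ccccc1
Why: Standard silylation of the primary allylic alcohol; the tert-butyldiphenylsilyl group is chosen because it must outlast the acidic oxidation of step 3 and must not act as a leaving group from the dienolate of step 5.

Step 3
Reactants: 5 (E)-5-(tert-butyldimethylsilyloxy)-1-(tert-butyldiphenylsilyloxy)-3-methylpent-2-ene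
Product: 6 (E)-5-(tert-butyldiphenylsilyloxy)-3-methylpent-3-enoic acid
Conditions: CrO3, H2SO4, acetone/H2O, 0 °C
Reagents that add atoms: water O
Why: Jones oxidation: the acidic medium cleaves the primary tert-butyldimethylsilyl ether and the freed alcohol is oxidised through the aldehyde hydrate to the acid in one pot, while the far more acid-stable diphenylsilyl ether stays; at 0 °C the β,γ-alkene is not expected to move into conjugation.

Step 4
Reactants: 6 (E)-5-(tert-butyldiphenylsilyloxy)-3-methylpent-3-enoic acid; 7 (S)-4-benzyloxazolidin-2-one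
Product: 9 (S)-4-benzyl-3-[(E)-5-(tert-butyldiphenylsilyloxy)-3-methylpent-3-enoyl]oxazolidin-2-one, via pivalic mixed anhydride 8 (not isolated)
Conditions: PivCl, Et3N, THF, −20 °C; then LiCl, 7, rt
Reagents that add atoms: none
Why: N-Acylation of the oxazolidinone by the mixed anhydride under LiCl/Et3N activation; no strong base is present, so the acyl group should stay deconjugated and E.

Step 5
Reactants: 9 (S)-4-benzyl-3-[(E)-5-(tert-butyldiphenylsilyloxy)-3-methylpent-3-enoyl]oxazolidin-2-one; 10 geranyl bromide
Product: 12 (S)-4-benzyl-3-[(2S,3E)-5-(tert-butyldiphenylsilyloxy)-2-geranyl-3-methylpent-3-enoyl]oxazolidin-2-one, via sodium dienolate 11 (not isolated)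
Conditions: NaN(SiMe3)2, THF, −78 °C; 10, −78 to −40 °C
Reagents that add atoms: none
Why: Evans asymmetric alkylation: the chelated Z-dienolate is alkylated at its α-carbon by the allylic bromide on the face away from the benzyl group, which sets C7 as (S) in this compound; the C3=C4 geometry is untouched because that bond stays a double bond in the dienolate, and silanolate is too poor a leaving group to be expelled at −78 °C.

Step 6
Reactants: 12 (S)-4-benzyl-3-[(2S,3E)-5-(tert-butyldiphenylsilyloxy)-2-geranyl-3-methylpent-3-enoyl]oxazolidin-2-one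
Product: 13 (2S,3E)-5-(tert-butyldiphenylsilyloxy)-2-geranyl-3-methylpent-3-en-1-ol
Conditions: LiBH4, MeOH, Et2O, 0 °C
Reagents that add atoms: none
Why: Reductive cleavage of the N-acyl oxazolidinone at the exocyclic carbonyl releases the auxiliary; the α-centre is not enolised, so C7 should be retained.

Step 7
Reactants: 13 (2S,3E)-5-(tert-butyldiphenylsilyloxy)-2-geranyl-3-methylpent-3-en-1-ol
Product: 14 tert-butyl{[(2E,4S)-4-geranyl-5-iodo-3-methylpent-2-en-1-yl]oxy}diphenylsilane
Conditions: I2, PPh3, imidazole, CH2Cl2, 0 °C to rt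
Reagents that add atoms: iodine II
Why: Appel-type iodination of the primary alcohol through its alkoxyphosphonium salt (SN2 at CH2); alkenes and silyl ether are inert and the stereocentre is not involved.

Step 8
Reactants: 14 tert-butyl{[(2E,4S)-4-geranyl-5-iodo-3-methylpent-2-en-1-yl]oxy}diphenylsilane
Product: 15 (2E,4S)-4-geranyl-5-iodo-3-methylpent-2-en-1-ol
Conditions: HF·pyridine, pyridine, THF, 0 °C to rt
Reagents that add atoms: none
Why: Fluoride-mediated desilylation under buffered, weakly acidic conditions, chosen over basic fluoride so that the primary iodide is neither displaced nor eliminated.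

Step 9
Reactants: 15 (2E,4S)-4-geranyl-5-iodo-3-methylpent-2-en-1-ol
Product: 16 (2S,3S,4S)-2,3-epoxy-4-geranyl-5-iodo-3-methylpentan-1-ol
Conditions: Ti(OiPr)4 (10 mol %), L-(+)-diisopropyl tartrate (12 mol %), t-BuOOH, 4 Å MS, CH2Cl2, −20 °C
Reagents that add atoms: tert-butyl hydroperoxide CC(C)(C)OO
Why: Sharpless asymmetric epoxidation: only the alkene whose allylic hydroxyl binds titanium is oxidised, so the two geranyl alkenes should be left; with the L-(+)-tartrate the E-allylic alcohol gives the (2S,3S)-epoxide, a reagent-controlled outcome expected to override the remote C7 centre. These carbons are the future C8 and its oxygenated neighbour.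

Step 10
Reactants: 16 (2S,3S,4S)-2,3-epoxy-4-geranyl-5-iodo-3-methylpentan-1-ol
Product: 17 (2S,3S,4S)-2,3-epoxy-4-geranyl-5-iodo-3-methyl-1-(triisopropylsilyloxy)pentane
Conditions: TIPSCl, imidazole, DMAP (cat.), CH2Cl2, rt
Reagents that add atoms: chlorotriisopropylsilane CC(C)[Si](Cl)(C(C)C)C(C)C
Why: Silylation under mildly basic conditions (a silyl triflate is avoided because it would activate the epoxide); the triisopropylsilyl ether is robust toward the organolithium of step 13 and the Lewis acid of step 14.

Step 11
Reactants: 18 1,3-dimethoxybenzene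
Product: 19 1,5-dimethoxycyclohexa-1,4-diene
Conditions: Li, NH3(l), t-BuOH, THF, −78 °C
Reagents that add atoms: none
Why: Birch reduction: the two methoxy groups direct protonation so that both remain on double bonds, giving the 1,4-diene with two enol ethers; tert-butanol as proton source limits over-reduction.

Step 12
Reactants: 19 1,5-dimethoxycyclohexa-1,4-diene; 20 prenyl bromide
Product: 22 1,5-dimethoxy-6-prenylcyclohexa-1,4-diene, via lithiated diene 21 (not isolated)
Conditions: t-BuLi, THF, −78 °C; 20, −78 °C to rt
Reagents that add atoms: none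
Why: The CH2 flanked by the two methoxy-bearing carbons is the most acidic position; its lithium pentadienide is alkylated at the central carbon by the allylic bromide (SN2).

Step 13
Reactants: 22 1,5-dimethoxy-6-prenylcyclohexa-1,4-diene; 17 (2S,3S,4S)-2,3-epoxy-4-geranyl-5-iodo-3-methyl-1-(triisopropylsilyloxy)pentane
Product: 24 6-[(2R,3S,4S)-3,4-epoxy-2-geranyl-3-methyl-5-(triisopropylsilyloxy)pentyl]-1,5-dimethoxy-6-prenylcyclohexa-1,4-diene, via lithiated prenyl diene 23 (not isolated)
Conditions: s-BuLi, THF, −78 to −40 °C; 17, −78 °C to rt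
Reagents that add atoms: none
Why: A second deprotonation at the same carbon gives a tertiary pentadienyl anion that should displace the primary iodide (SN2) and create the quaternary carbon that becomes C5; its two arms are identical, so no stereochemical issue arises. Epoxide and silyl ether are expected to tolerate the carbanion at low temperature.

Step 14
Reactants: 24 6-[(2R,3S,4S)-3,4-epoxy-2-geranyl-3-methyl-5-(triisopropylsilyloxy)pentyl]-1,5-dimethoxy-6-prenylcyclohexa-1,4-diene
Product: 26 (1S,5S,7R,8S)-7-geranyl-4-methoxy-8-methyl-5-prenyl-8-[(1R)-2-(triisopropylsilyloxy)-1-(trimethylsilyloxy)ethyl]bicyclo[3.3.1]non-3-en-9-one, via C9 oxocarbenium triflate 25 (not isolated)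
Conditions: TMSOTf, 2,6-lutidine, CH2Cl2, −78 °C; aq. NaHCO3
Reagents that add atoms: trimethylsilyl trifluoromethanesulfonate C[Si](C)(C)OS(=O)(=O)C(F)(F)F; water O
Why: TMSOTf silylates the epoxide oxygen and the tertiary C8–O bond, the one not deactivated by the neighbouring silyloxymethyl group, lengthens; the β-carbon of one enol ether arm (future C1) attacks C8 anti to the departing oxygen, forming C1–C8, closing ring A (C1–C9–C5–C6–C7–C8) in the 6-exo-tet mode and leaving the oxygen on the exocyclic carbon as its trimethylsilyl ether. The closest known reaction type is the Lewis-acid-mediated epoxide-opening cyclisation of 6,6-disubstituted 1,5-dimethoxycyclohexa-1,4-dienes to bicyclo[3.3.1]nonanes, a relative of epoxide-initiated cation–olefin cyclisation. C8 is set by inversion at the epoxide carbon made in step 9, so it is reagent-derived and independent of conformation. C5 and C1 are set together by the choice of arm: only one arm lets ring A form as a chair with the C7 geranyl group equatorial and the diene ring spanning C1 and C5 diaxially, whereas the other would need geranyl axial and pointing into ring B, or a boat. The C7 centre from step 5 therefore secures the group selectivity that the step needs. The chemoselectivity needed, enol ether over the three trisubstituted alkenes, rests on the far higher nucleophilicity of the enol ether and on the six-membered ring being the only unstrained closure. The oxocarbenium ion 25 cannot lose a proton (C1 becomes a bridgehead, C5 is quaternary) and cannot be captured by the new silyl ether oxygen, which sits on the equatorial C8 substituent anti to C9, so the quench should hydrolyse it to the C9 ketone. The second enol ether is untouched and marks C4.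

Step 15
Reactants: 26 (1S,5S,7R,8S)-7-geranyl-4-methoxy-8-methyl-5-prenyl-8-[(1R)-2-(triisopropylsilyloxy)-1-(trimethylsilyloxy)ethyl]bicyclo[3.3.1]non-3-en-9-one
Product: 27 (1R,5S,7R,8S)-7-geranyl-4-methoxy-8-methyl-5-prenyl-8-[(1R)-2-(triisopropylsilyloxy)-1-(trimethylsilyloxy)ethyl]bicyclo[3.3.1]non-3-ene-2,9-dione
Conditions: t-BuOOH, PhI(OAc)2, Cs2CO3, EtOAc, −20 °C
Reagents that add atoms: tert-butyl hydroperoxide CC(C)(C)OO
Why: Radical allylic oxidation by tert-butylperoxy radicals: the C2–H bonds are the weakest in the molecule because the radical is allylic to the enol ether and stabilised by its oxygen, and the peroxide formed collapses under base to the C2 ketone. This oxidation type is established on bicyclic methyl enol ethers of this family that carry prenyl-type chains, and it converts the acid-labile enol ether into a robust vinylogous ester.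

Step 16
Reactants: 27 (1R,5S,7R,8S)-7-geranyl-4-methoxy-8-methyl-5-prenyl-8-[(1R)-2-(triisopropylsilyloxy)-1-(trimethylsilyloxy)ethyl]bicyclo[3.3.1]non-3-ene-2,9-dione
Product: 28 (1R,5S,7R,8S)-8-[(1R)-1,2-dihydroxyethyl]-7-geranyl-4-methoxy-8-methyl-5-prenylbicyclo[3.3.1]non-3-ene-2,9-dione
Conditions: Bu4NF, AcOH, THF, 0 °C to rt
Reagents that add atoms: none
Why: Fluoride cleaves both silyl ethers; acetic acid buffers the medium so that the alkoxides do not add to the neighbouring carbonyl groups.

Step 17
Reactants: 28 (1R,5S,7R,8S)-8-[(1R)-1,2-dihydroxyethyl]-7-geranyl-4-methoxy-8-methyl-5-prenylbicyclo[3.3.1]non-3-ene-2,9-dione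
Product: 29 (1R,5S,7R,8S)-7-geranyl-4-methoxy-8-methyl-2,9-dioxo-5-prenylbicyclo[3.3.1]non-3-ene-8-carbaldehyde
Conditions: NaIO4, THF/pH 7 buffer, 0 °C to rt
Reagents that add atoms: none
Why: Malaprade glycol cleavage through the cyclic periodate ester under neutral conditions; the aldehyde sits on the quaternary C8 and can neither epimerise nor enolise.

Step 18
Reactants: 29 (1R,5S,7R,8S)-7-geranyl-4-methoxy-8-methyl-2,9-dioxo-5-prenylbicyclo[3.3.1]non-3-ene-8-carbaldehyde
Product: 30 (1R,5S,7R,8S)-7-geranyl-4-methoxy-8-methyl-5-prenyl-8-vinylbicyclo[3.3.1]non-3-ene-2,9-dione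
Conditions: Ph3PCH3Br, KN(SiMe3)2, THF, 0 °C; 29, −78 to 0 °C
Reagents that add atoms: methyltriphenylphosphonium bromide C[P+](c1ccccc1)(c1ccccc1)c1ccccc1.[Br-]
Why: Wittig methylenation; the aldehyde should react far faster than the hindered C9 ketone or the vinylogous ester carbonyl, and a slight deficit of base avoids deprotonation elsewhere.

Step 19
Reactants: 30 (1R,5S,7R,8S)-7-geranyl-4-methoxy-8-methyl-5-prenyl-8-vinylbicyclo[3.3.1]non-3-ene-2,9-dione; 20 prenyl bromide
Product: 32 (1R,5S,7R,8S)-7-geranyl-4-methoxy-8-methyl-1,5-diprenyl-8-vinylbicyclo[3.3.1]non-3-ene-2,9-dione, via bridgehead lithium compound 31 (not isolated)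
Conditions: LiN(iPr)2, THF, −78 °C; 20, −78 to 0 °C
Reagents that add atoms: none
Why: Deprotonation of C1, which lies between the C2 and C9 carbonyls, gives a configurationally fixed bridgehead carbanion (not an enolate) that the allylic bromide alkylates with retention, the only course open at a bridgehead. This lithiation/alkylation is established for methyl enol ethers of bicyclo[3.3.1]nonane-2,4,9-triones with a quaternary C8 neighbour.

Step 20
Reactants: 32 (1R,5S,7R,8S)-7-geranyl-4-methoxy-8-methyl-1,5-diprenyl-8-vinylbicyclo[3.3.1]non-3-ene-2,9-dione; 33 1-bromo-2-methylprop-1-ene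
Product: 35 (1R,5S,7R,8S)-7-geranyl-8-homoprenyl-4-methoxy-8-methyl-1,5-diprenylbicyclo[3.3.1]non-3-ene-2,9-dione, via B-alkyl-9-BBN adduct 34 (not isolated)
Conditions: 9-BBN, THF, rt to 40 °C; then 33, Pd(dppf)Cl2 (cat.), AsPh3 (cat.), Cs2CO3, DMF/H2O, rt to 50 °C
Reagents that add atoms: none
Why: 9-BBN adds to the only monosubstituted alkene, boron at the terminal carbon, much faster than it attacks trisubstituted alkenes or reduces the C9 ketone (now between two quaternary carbons) and the vinylogous ester. The B-alkyl Suzuki–Miyaura coupling with the alkenyl bromide then completes the homoprenyl chain in the same flask; C8 is not touched.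

Step 21
Reactants: 36 3-hydroxybenzoic acid
Product: 37 tert-butyldimethylsilyl 3-(tert-butyldimethylsilyloxy)benzoate
Conditions: TBSCl, imidazole, DMF, rt
Reagents that add atoms: tert-butyl(chloro)dimethylsilane CC(C)(C)[Si](C)(C)Cl
Why: Silylation of both the carboxylic acid and the phenol; the silyl ester is the handle for step 22.

Step 22
Reactants: 37 tert-butyldimethylsilyl 3-(tert-butyldimethylsilyloxy)benzoate
Product: 38 3-(tert-butyldimethylsilyloxy)benzoyl chloride
Conditions: (COCl)2, DMF (cat.), CH2Cl2, 0 °C to rt
Reagents that add atoms: oxalyl chloride ClC(=O)C(=O)Cl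
Why: Silyl esters are converted into acid chlorides by oxalyl chloride/DMF under neutral conditions with release of the chlorosilane, so the aryl silyl ether should survive.

Step 23
Reactants: 35 (1R,5S,7R,8S)-7-geranyl-8-homoprenyl-4-methoxy-8-methyl-1,5-diprenylbicyclo[3.3.1]non-3-ene-2,9-dione; 38 3-(tert-butyldimethylsilyloxy)benzoyl chloride
Product: 40 (1S,5S,7R,8S)-3-[3-(tert-butyldimethylsilyloxy)benzoyl]-7-geranyl-8-homoprenyl-4-methoxy-8-methyl-1,5-diprenylbicyclo[3.3.1]non-3-ene-2,9-dione, via C3-lithio compound 39 (not isolated)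
Conditions: lithium 2,2,6,6-tetramethylpiperidide, THF, −78 °C; 38, −78 °C to rt
Reagents that add atoms: none
Why: The C3–H of the vinylogous ester, the only acidic position left, is removed by the hindered amide and the alkenyllithium is acylated by the aroyl chloride; directed C3 lithiation/acylation is established for this ring system.

Step 24
Reactants: 40 (1S,5S,7R,8S)-3-[3-(tert-butyldimethylsilyloxy)benzoyl]-7-geranyl-8-homoprenyl-4-methoxy-8-methyl-1,5-diprenylbicyclo[3.3.1]non-3-ene-2,9-dione
Product: 41 (1S,5S,7R,8S)-7-geranyl-8-homoprenyl-4-hydroxy-3-(3-hydroxybenzoyl)-8-methyl-1,5-diprenylbicyclo[3.3.1]non-3-ene-2,9-dione (CNP0285073.1)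
Conditions: LiOH, dioxane/H2O, 90 °C; then 1 M HCl, 0 °C
Reagents that add atoms: lithium hydroxide [Li+].[OH-]
Why: Hydroxide adds to C4 and expels methoxide (addition–elimination on the 3-acyl vinylogous ester) and cleaves the aryl silyl ether. The resulting dianion resists further attack, and brief cold acidification frees the enolised triketone and the phenol without inviting cyclisation onto the prenyl groups.

## Compound list

1 | tert-butyl(but-3-yn-1-yloxy)dimethylsilane | C#CCCO[Si](C)(C)C(C)(C)C | starting material
2 | [(E)-4-(tert-butyldimethylsilyloxy)-2-methylbut-1-enyl]dimethylalane | C[Al](C)/C=C(\C)CCO[Si](C)(C)C(C)(C)C | intermediate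
3 | lithium butyl[(E)-4-(tert-butyldimethylsilyloxy)-2-methylbut-1-enyl]dimethylaluminate | [Li+].CCCC[Al-](C)(C)/C=C(\C)CCO[Si](C)(C)C(C)(C)C | intermediate
4 | (E)-5-(tert-butyldimethylsilyloxy)-3-methylpent-2-en-1-ol | OC/C=C(\C)CCO[Si](C)(C)C(C)(C)C | intermediate
5 | (E)-5-(tert-butyldimethylsilyloxy)-1-(tert-butyldiphenylsilyloxy)-3-methylpent-2-ene | CC(C)(C)[Si](C)(C)OCC/C(C)=C/CO[Si](c1ccccc1)(c1ccccc1)C(C)(C)C | intermediate
6 | (E)-5-(tert-butyldiphenylsilyloxy)-3-methylpent-3-enoic acid | OC(=O)C/C(C)=C/CO[Si](c1ccccc1)(c1ccccc1)C(C)(C)C | intermediate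
7 | (S)-4-benzyloxazolidin-2-one | O=C1OC[C@H](Cc2ccccc2)N1 | starting material
8 | mixed anhydride of 6 and pivalic acid | CC(C)(C)C(=O)OC(=O)C/C(C)=C/CO[Si](c1ccccc1)(c1ccccc1)C(C)(C)C | intermediate
9 | (S)-4-benzyl-3-[(E)-5-(tert-butyldiphenylsilyloxy)-3-methylpent-3-enoyl]oxazolidin-2-one | O=C(C/C(C)=C/CO[Si](c1ccccc1)(c1ccccc1)C(C)(C)C)N1C(=O)OC[C@@H]1Cc1ccccc1 | intermediate
10 | geranyl bromide, (E)-1-bromo-3,7-dimethylocta-2,6-diene | CC(C)=CCC/C(C)=C/CBr | starting material
11 | sodium (Z)-dienolate of 9 | [Na+].[O-]/C(=C\C(C)=C\CO[Si](c1ccccc1)(c1ccccc1)C(C)(C)C)N1C(=O)OC[C@@H]1Cc1ccccc1 | intermediate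
12 | (S)-4-benzyl-3-[(2S,3E)-5-(tert-butyldiphenylsilyloxy)-2-geranyl-3-methylpent-3-enoyl]oxazolidin-2-one | CC(C)=CCC/C(C)=C/C[C@@H](/C(C)=C/CO[Si](c1ccccc1)(c1ccccc1)C(C)(C)C)C(=O)N1C(=O)OC[C@@H]1Cc1ccccc1 | intermediate
13 | (2S,3E)-5-(tert-butyldiphenylsilyloxy)-2-geranyl-3-methylpent-3-en-1-ol | CC(C)=CCC/C(C)=C/C[C@@H](/C(C)=C/CO[Si](c1ccccc1)(c1ccccc1)C(C)(C)C)CO | intermediate
14 | tert-butyl{[(2E,4S)-4-geranyl-5-iodo-3-methylpent-2-en-1-yl]oxy}diphenylsilane | CC(C)=CCC/C(C)=C/C[C@@H](/C(C)=C/CO[Si](c1ccccc1)(c1ccccc1)C(C)(C)C)CI | intermediate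
15 | (2E,4S)-4-geranyl-5-iodo-3-methylpent-2-en-1-ol | CC(C)=CCC/C(C)=C/C[C@@H](/C(C)=C/CO)CI | intermediate
16 | (2S,3S,4S)-2,3-epoxy-4-geranyl-5-iodo-3-methylpentan-1-ol | CC(C)=CCC/C(C)=C/C[C@@H]([C@]1(C)O[C@H]1CO)CI | intermediate
17 | (2S,3S,4S)-2,3-epoxy-4-geranyl-5-iodo-3-methyl-1-(triisopropylsilyloxy)pentane | CC(C)=CCC/C(C)=C/C[C@@H]([C@]1(C)O[C@H]1CO[Si](C(C)C)(C(C)C)C(C)C)CI | intermediate
18 | 1,3-dimethoxybenzene | COc1cccc(OC)c1 | starting material
19 | 1,5-dimethoxycyclohexa-1,4-diene | COC1=CCC=C(OC)C1 | intermediate
20 | prenyl bromide, 1-bromo-3-methylbut-2-ene | CC(C)=CCBr | starting material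
21 | 6-lithio-1,5-dimethoxycyclohexa-1,4-diene | [Li]C1C(OC)=CCC=C1OC | intermediate
22 | 1,5-dimethoxy-6-prenylcyclohexa-1,4-diene | COC1=CCC=C(OC)C1CC=C(C)C | intermediate
23 | 6-lithio-1,5-dimethoxy-6-prenylcyclohexa-1,4-diene | [Li]C1(CC=C(C)C)C(OC)=CCC=C1OC | intermediate
24 | 6-[(2R,3S,4S)-3,4-epoxy-2-geranyl-3-methyl-5-(triisopropylsilyloxy)pentyl]-1,5-dimethoxy-6-prenylcyclohexa-1,4-diene | CC(C)=CCC/C(C)=C/C[C@@H]([C@]2(C)O[C@H]2CO[Si](C(C)C)(C(C)C)C(C)C)CC3(CC=C(C)C)C(OC)=CCC=C3OC | intermediate
25 | C9 O-methyl oxocarbenium triflate corresponding to 26 | CC(C)=CCC/C(C)=C/C[C@@H]1C[C@]2(CC=C(C)C)C(=[O+]C)[C@@H](CC=C2OC)[C@@]1(C)[C@@H](O[Si](C)(C)C)CO[Si](C(C)C)(C(C)C)C(C)C.[O-]S(=O)(=O)C(F)(F)F | intermediate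
26 | (1S,5S,7R,8S)-7-geranyl-4-methoxy-8-methyl-5-prenyl-8-[(1R)-2-(triisopropylsilyloxy)-1-(trimethylsilyloxy)ethyl]bicyclo[3.3.1]non-3-en-9-one | CC(C)=CCC/C(C)=C/C[C@@H]1C[C@]2(CC=C(C)C)C(=O)[C@@H](CC=C2OC)[C@@]1(C)[C@@H](O[Si](C)(C)C)CO[Si](C(C)C)(C(C)C)C(C)C | intermediate
27 | (1R,5S,7R,8S)-7-geranyl-4-methoxy-8-methyl-5-prenyl-8-[(1R)-2-(triisopropylsilyloxy)-1-(trimethylsilyloxy)ethyl]bicyclo[3.3.1]non-3-ene-2,9-dione | CC(C)=CCC/C(C)=C/C[C@@H]1C[C@]2(CC=C(C)C)C(=O)[C@@H](C(=O)C=C2OC)[C@@]1(C)[C@@H](O[Si](C)(C)C)CO[Si](C(C)C)(C(C)C)C(C)C | intermediate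
28 | (1R,5S,7R,8S)-8-[(1R)-1,2-dihydroxyethyl]-7-geranyl-4-methoxy-8-methyl-5-prenylbicyclo[3.3.1]non-3-ene-2,9-dione | CC(C)=CCC/C(C)=C/C[C@@H]1C[C@]2(CC=C(C)C)C(=O)[C@@H](C(=O)C=C2OC)[C@@]1(C)[C@@H](O)CO | intermediate
29 | (1R,5S,7R,8S)-7-geranyl-4-methoxy-8-methyl-2,9-dioxo-5-prenylbicyclo[3.3.1]non-3-ene-8-carbaldehyde | CC(C)=CCC/C(C)=C/C[C@@H]1C[C@]2(CC=C(C)C)C(=O)[C@@H](C(=O)C=C2OC)[C@@]1(C)C=O | intermediate
30 | (1R,5S,7R,8S)-7-geranyl-4-methoxy-8-methyl-5-prenyl-8-vinylbicyclo[3.3.1]non-3-ene-2,9-dione | CC(C)=CCC/C(C)=C/C[C@@H]1C[C@]2(CC=C(C)C)C(=O)[C@@H](C(=O)C=C2OC)[C@@]1(C)C=C | intermediate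
31 | C1-lithio derivative of 30 | CC(C)=CCC/C(C)=C/C[C@@H]1C[C@]2(CC=C(C)C)C(=O)[C@@]([Li])(C(=O)C=C2OC)[C@@]1(C)C=C | intermediate
32 | (1R,5S,7R,8S)-7-geranyl-4-methoxy-8-methyl-1,5-diprenyl-8-vinylbicyclo[3.3.1]non-3-ene-2,9-dione | CC(C)=CCC/C(C)=C/C[C@@H]1C[C@]2(CC=C(C)C)C(=O)[C@@](CC=C(C)C)(C(=O)C=C2OC)[C@@]1(C)C=C | intermediate
33 | 1-bromo-2-methylprop-1-ene | CC(C)=CBr | starting material
34 | B-alkyl-9-borabicyclo[3.3.1]nonane adduct of 32 (boron on the terminal carbon of the former vinyl group) | CC(C)=CCC/C(C)=C/C[C@@H]1C[C@]2(CC=C(C)C)C(=O)[C@@](CC=C(C)C)(C(=O)C=C2OC)[C@@]1(C)CCB1C2CCCC1CCC2 | intermediate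
35 | (1R,5S,7R,8S)-7-geranyl-8-homoprenyl-4-methoxy-8-methyl-1,5-diprenylbicyclo[3.3.1]non-3-ene-2,9-dione | CC(C)=CCC/C(C)=C/C[C@@H]1C[C@]2(CC=C(C)C)C(=O)[C@@](CC=C(C)C)(C(=O)C=C2OC)[C@@]1(C)CCC=C(C)C | intermediate
36 | 3-hydroxybenzoic acid | OC(=O)c1cccc(O)c1 | starting material
37 | tert-butyldimethylsilyl 3-(tert-butyldimethylsilyloxy)benzoate | CC(C)(C)[Si](C)(C)OC(=O)c1cccc(O[Si](C)(C)C(C)(C)C)c1 | intermediate
38 | 3-(tert-butyldimethylsilyloxy)benzoyl chloride | ClC(=O)c1cccc(O[Si](C)(C)C(C)(C)C)c1 | intermediate
39 | C3-lithio derivative of 35 | CC(C)=CCC/C(C)=C/C[C@@H]1C[C@]2(CC=C(C)C)C(=O)[C@@](CC=C(C)C)(C(=O)C([Li])=C2OC)[C@@]1(C)CCC=C(C)C | intermediate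
40 | (1S,5S,7R,8S)-3-[3-(tert-butyldimethylsilyloxy)benzoyl]-7-geranyl-8-homoprenyl-4-methoxy-8-methyl-1,5-diprenylbicyclo[3.3.1]non-3-ene-2,9-dione | CC(C)=CCC/C(C)=C/C[C@@H]1C[C@]2(CC=C(C)C)C(=O)[C@@](CC=C(C)C)(C(=O)C(C(=O)c3cccc(O[Si](C)(C)C(C)(C)C)c3)=C2OC)[C@@]1(C)CCC=C(C)C | intermediate
41 | (1S,5S,7R,8S)-7-geranyl-8-homoprenyl-4-hydroxy-3-(3-hydroxybenzoyl)-8-methyl-1,5-diprenylbicyclo[3.3.1]non-3-ene-2,9-dione (CNP0285073.1) | CC(C)=CCC/C(C)=C/C[C@@H]1C[C@]2(CC=C(C)C)C(=O)[C@@](CC=C(C)C)(C(=O)C(C(=O)c3cccc(O)c3)=C2O)[C@@]1(C)CCC=C(C)C | target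

## Step count and least certain steps

Total step count: 24. Longest linear sequence: 20 (steps 1–10, 13–20, 23, 24). Steps 11–12 (diene) and 21–22 (acid chloride) are convergent branches.

**Step 14 (key step).**
- What may go wrong: ionisation of the C8–O bond could run ahead of C–C bond formation, because C8 is fully substituted and sits next to a branched carbon, so backside approach is slow. A free tertiary cation would lose the stereochemical information of the epoxide, accept a hydride shift from the neighbouring carbon (giving a ketone) or lose a proton. Premature hydrolysis of the enol ethers by adventitious acid is the second hazard.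
- Fallback (allylic-cation closure of the same bond, from 14 back to 30): iodide 14 would alkylate the lithio diene 23 (s-BuLi, THF, −78 °C) to give the silyl-protected allylic ether diene F1. Bu4NF would free the allylic alcohol F2, and Ac2O/pyridine would give the allylic acetate F3. TMSOTf/2,6-lutidine at −78 °C would ionise the acetate; one enol ether arm should capture the tertiary terminus of the allyl cation in the same chair (the eight-membered alternative being unfavourable), giving after aqueous quench the C8-vinyl bicyclic enol ether ketone F4. Allylic oxidation under the conditions of step 15 would return the route to 30.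
- Trade-off: this path is four steps shorter, but C8 would then rest only on the chair preference for axial methyl over axial vinyl and not on inversion, which is why it is the fallback.

**Step 13.**
- What may go wrong: displacement of a β-branched primary iodide by a tertiary, delocalised carbanion may be outrun by proton transfer or E2 elimination toward the 1,1-disubstituted alkene, since the anion is also a strong base.
- Fallback (reversed order of the two alkylations, from 17 and 21 back to 24): the less hindered secondary anion 21 would be alkylated with iodide 17 to give the mono-alkylated epoxy diene F5. Deprotonation of F5 (t-BuLi, THF, −78 °C) and trapping with the reactive allylic bromide 20 would then form the quaternary carbon and give 24.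

**Step 19.**
- What may go wrong: lithiation at the vinylic C3–H may compete with bridgehead lithiation, or deprotonation of the hindered C1–H may be incomplete, so that alkylation is partial or misdirected.
- Fallback (blocking group, from 30 back to 32): 30 would be silylated at C3 (lithium 2,2,6,6-tetramethylpiperidide with Me3SiCl in situ, THF, −78 °C) to give the C3-trimethylsilyl vinylogous ester F6. LiN(iPr)2 followed by 20 would then give the C1-prenylated C3-silyl compound F7, and Bu4NF would remove the silyl group to give 32.

**Step 20.**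
- What may go wrong: the B-alkyl group sits on a carbon chain flanked by two quaternary centres, so boron-to-palladium transmetalation may be slow, letting protodeboronation or β-hydride elimination compete. Prolonged heating with excess borane could also begin to reduce a carbonyl group.
- Fallback (stepwise Negishi route, from 32 back to 35): hydroboration with 9-BBN and oxidative work-up (NaBO3) would give the primary alcohol F8. I2/PPh3/imidazole would give the primary iodide F9, and zinc insertion (Zn dust, LiCl, THF) the alkylzinc iodide F10. Negishi coupling of F10 with 33 under Pd(PPh3)4 catalysis would give 35.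

## Further compounds

F1 | step 14 | 6-[(2R,3E)-5-(tert-butyldiphenylsilyloxy)-2-geranyl-3-methylpent-3-enyl]-1,5-dimethoxy-6-prenylcyclohexa-1,4-diene | CC(C)=CCC/C(C)=C/C[C@@H](/C(C)=C/CO[Si](c1ccccc1)(c1ccccc1)C(C)(C)C)CC1(CC=C(C)C)C(OC)=CCC=C1OC
F2 | step 14 | (2E,4R)-5-(2,6-dimethoxy-1-prenylcyclohexa-2,5-dien-1-yl)-4-geranyl-3-methylpent-2-en-1-ol | CC(C)=CCC/C(C)=C/C[C@@H](/C(C)=C/CO)CC1(CC=C(C)C)C(OC)=CCC=C1OC
F3 | step 14 | (2E,4R)-5-(2,6-dimethoxy-1-prenylcyclohexa-2,5-dien-1-yl)-4-geranyl-3-methylpent-2-en-1-yl acetate | CC(C)=CCC/C(C)=C/C[C@@H](/C(C)=C/COC(C)=O)CC1(CC=C(C)C)C(OC)=CCC=C1OC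
F4 | step 14 | (1S,5S,7R,8S)-7-geranyl-4-methoxy-8-methyl-5-prenyl-8-vinylbicyclo[3.3.1]non-3-en-9-one | CC(C)=CCC/C(C)=C/C[C@@H]1C[C@]2(CC=C(C)C)C(=O)[C@@H](CC=C2OC)[C@@]1(C)C=C
F5 | step 13 | 6-[(2R,3S,4S)-3,4-epoxy-2-geranyl-3-methyl-5-(triisopropylsilyloxy)pentyl]-1,5-dimethoxycyclohexa-1,4-diene | CC(C)=CCC/C(C)=C/C[C@@H]([C@]1(C)O[C@H]1CO[Si](C(C)C)(C(C)C)C(C)C)CC1C(OC)=CCC=C1OC
F6 | step 19 | (1S,5S,7R,8S)-7-geranyl-4-methoxy-8-methyl-5-prenyl-3-(trimethylsilyl)-8-vinylbicyclo[3.3.1]non-3-ene-2,9-dione | CC(C)=CCC/C(C)=C/C[C@@H]1C[C@]2(CC=C(C)C)C(=O)[C@@H](C(=O)C([Si](C)(C)C)=C2OC)[C@@]1(C)C=C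
F7 | step 19 | C1-prenyl derivative of F6 (7-geranyl-4-methoxy-8-methyl-1,5-diprenyl-3-(trimethylsilyl)-8-vinylbicyclo[3.3.1]non-3-ene-2,9-dione, core as in 32) | CC(C)=CCC/C(C)=C/C[C@@H]1C[C@]2(CC=C(C)C)C(=O)[C@@](CC=C(C)C)(C(=O)C([Si](C)(C)C)=C2OC)[C@@]1(C)C=C
F8 | step 20 | (1R,5S,7R,8S)-7-geranyl-8-(2-hydroxyethyl)-4-methoxy-8-methyl-1,5-diprenylbicyclo[3.3.1]non-3-ene-2,9-dione | CC(C)=CCC/C(C)=C/C[C@@H]1C[C@]2(CC=C(C)C)C(=O)[C@@](CC=C(C)C)(C(=O)C=C2OC)[C@@]1(C)CCO
F9 | step 20 | (1R,5S,7R,8S)-7-geranyl-8-(2-iodoethyl)-4-methoxy-8-methyl-1,5-diprenylbicyclo[3.3.1]non-3-ene-2,9-dione | CC(C)=CCC/C(C)=C/C[C@@H]1C[C@]2(CC=C(C)C)C(=O)[C@@](CC=C(C)C)(C(=O)C=C2OC)[C@@]1(C)CCI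
F10 | step 20 | alkylzinc iodide from F9 (zinc on the terminal carbon of the two-carbon chain at C8) | CC(C)=CCC/C(C)=C/C[C@@H]1C[C@]2(CC=C(C)C)C(=O)[C@@](CC=C(C)C)(C(=O)C=C2OC)[C@@]1(C)CC[Zn]I
A1 | alternative 1 | (S)-4-geranyl-3-methylcyclohex-2-en-1-one | CC(C)=CCC/C(C)=C/C[C@@H]1CCC(=O)C=C1C
A2 | alternative 1 | 4-geranyl-3-homoprenyl-3-methyl-2-prenylcyclohexanone (C7 and C8 as in 41) | CC(C)=CCC/C(C)=C/C[C@@H]1CCC(=O)[C@H](CC=C(C)C)[C@@]1(C)CCC=C(C)C
A3 | alternative 2 | silyl-protected bicyclic trione with a methyl ester at C7 in place of geranyl | COC(=O)[C@@H]1C[C@]2(CC=C(C)C)C(=O)[C@@](CC=C(C)C)(C(=O)C(C(=O)c3cccc(O[Si](C)(C)C(C)(C)C)c3)=C2O)[C@@]1(C)CCC=C(C)C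
A4 | alternative 3 | (E)-5,9-dimethyldeca-4,8-dienal | CC(C)=CCC/C(C)=C/CCC=O
A5 | alternative 3 | methyl vinyl ketone | CC(=O)C=C
A6 | alternative 3 | (S)-4-geranylcyclohex-2-en-1-one | CC(C)=CCC/C(C)=C/C[C@@H]1CCC(=O)C=C1
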